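## Structural features

The target is a flavanone. Ring A, a phloroglucinol-type benzene, is fused through C4a and C8a to the dihydropyranone ring C (O1, C2, C3, C4=O), and ring B is attached at C2 through the C2–C1' bond. C2 is the only stereocentre, (S) (priorities O1 > C1' > C3 > H), and has no stereogenic neighbour. It is benzylic, an aryl ether carbon and β to the C4 ketone, so base can open ring C to the 2'-hydroxychalcone and re-close it without facial preference. Ring A carries the hydrogen-bonded 5-OH, the acidic 7-OH (para to the carbonyl) and a 3-methylbut-2-enyl (prenyl) group at C6 between them. Ring B carries 3'-OH, 4'-OMe and the second prenyl group at C2', the crowded carbon between C1' and C3'. The fragile parts are the two trisubstituted alkenes, each ortho to a free phenol (acid closes them to 2,2-dimethylchromans; hydrogenation and oxidants attack them), the three phenols, and the epimerisable C2. The real difficulty is regiochemistry: C6 and C8 of ring A are electronically almost equal and C2' is the least accessible carbon of ring B, so intermolecular prenylation cannot be expected to select these two sites. The key step exploits the fact that O5 has only one free ortho carbon (C6; the other is the ring-fusion carbon C4a) and O3' has only one (C2'; the other is the methoxy-bearing C4'), so an allyl group passed from each oxygen to its ortho carbon can only arrive where a prenyl group is required. The skeleton, the oxygenation pattern and the (S)-centre are all present in hesperetin, so only two C–C bonds have to be made.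

## Logic of the disconnections

**10 ⇒ 9.** The only cut is the O7–Si bond. O7 must stay masked until the end, because the 7-OH is the most acidic phenol: left free it would be etherified first, and its ether would rearrange to C8 or C6. Nothing is gained in skeleton. The demand on the forward step is a cleavage that is neither acidic (prenyl groups next to phenols) nor basic (C2), which points to a silyl ether and buffered fluoride.

**9 ⇒ 8.** The C6–CH2 and C2'–CH2 bonds are cut and the dimethyl-bearing allyl termini are re-attached to O5 and O3'. This removes both C-prenyl groups at once and replaces a regiochemical problem on two aromatic rings by two O-alkylations. The forward step is a double [3,3] shift. It requires that the allyl group be attached through its tertiary carbon (so that inversion gives the normal prenyl group), that both ethers shift ortho, and that conditions stay neutral so that C2 in 8 and 9 is untouched.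

**8 ⇒ 7.** Each vinyl group is traced back to an ethynyl group. A tertiary allyl electrophile cannot be put on a phenol by direct substitution without scrambling to the primary isomer, whereas the tertiary propargyl electrophile can, under copper catalysis. The forward step must stop cleanly at the alkene.

**7 ⇒ 3 + 6 (6 from 4 and 5).** The two O–C(tertiary) bonds at O5 and O3' are cut, giving the two free phenols of 3 and the activated ester 6 of alcohol 4. The forward step must alkylate both a normal phenol and the chelated, peri-hindered 5-OH, and the base needed must not open ring C or strip the O7 protecting group.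

**3 ⇒ 1 + 2.** The O7–Si bond is cut. Selectivity rests on acidity: only the 7-OH of 1 is ionised by a tertiary amine. The silyl group is triisopropylsilyl and not tert-butyldimethylsilyl, because a silyl ether of a phenol para to a ketone is readily removed by amidine bases and the smaller group would not survive the etherification; the bulkier group is still cleaved by fluoride.

## Other disconnections considered

**Alternative 1:** Ring C is cut at C4a–C4, C4–C3 and O1–C2, dividing the molecule into the ring A iodophenol A1 and the ring B arylacetylene A2. In the forward direction a palladium-catalysed carbonylative Sonogashira coupling, followed in the same flask by 6-endo closure of the phenol onto the alkyne carbon, would give the tris(methoxymethyl) flavone A3.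
- In its favour: it is convergent, forms three bonds and a ring in one operation, fixes every substituent position in the fragments, and never has to alkylate a chelated hydroxyl. On bonds formed per step and on independence from the reactivity of O5 it is the better plan.
- Against it: A3 is achiral, so C2 would have to be created by enantioselective 1,4-reduction of the C2=C3 bond next to an ortho-substituted ring B, in the presence of two other alkenes. 5-Exo closure to an aurone competes with the 6-endo mode. A1 and A2 each need a regiocontrolled prenylation of their own, so the ring A and ring B problem is moved, not removed. The three acetal groups come off with acid on a bis(ortho-prenylphenol).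
- Comparison: the chosen plan obtains the stereocentre from the chiral pool and uses five steps; this alternative would need well over twice that and an asymmetric step of uncertain chemoselectivity.

**Alternative 2:** Ring B is cut at C2'–C3' and C1'–C6'. 3-Methoxyfuran A4 and the prenylated alkynoate A5 would undergo a Diels–Alder reaction, and opening of the oxygen bridge would give the benzoate A6.
- In its favour: the polarity match (the enol-ether carbon C2 of A4 with the β-carbon of A5) places the prenyl group next to the new hydroxyl and the ester para to the methoxy group, so the contiguous 1,2,3,4-pattern of ring B arises without any substitution on a benzene ring. On certainty of the ring B regiochemistry it is the equal of the chosen plan, and like it relies on a pericyclic step with substrate-controlled orientation.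
- Against it: it delivers only ring B, as an ester. Adjustment to the aldehyde level, condensation with a separately prenylated ring A unit and an enantioselective oxa-Michael closure would all remain, and these contain both the C6/C8 problem and the stereocentre. Acid-promoted opening of the bridge generates a phenol ortho to a prenyl group under the conditions that favour chroman formation. A4 is a sensitive diene.
- Comparison: on step economy and on stereochemistry the chosen plan is clearly ahead.

**Alternative 3:** The C4–C4a bond is cut. The (S)-3-aryl-3-aryloxypropanoyl chloride A7 would close ring C by intramolecular Friedel–Crafts acylation to the tris(silyl) flavanone A8.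
- In its favour: the aryloxy ring of A7 is symmetric about the O1–C6 axis, so both ortho carbons give the same product and the C6/C8 question does not arise. On this point it is the equal of the chosen plan, and it is the better plan in not needing to alkylate a chelated hydroxyl or depending on a chiral-pool supply.
- Against it: acid chloride formation and a Lewis acid must be tolerated by two prenyl groups and three aryl silyl ethers. The stereocentre of A7 is a para-methoxybenzylic aryl ether, which ionises easily (racemisation) or eliminates to the cinnamoyl derivative. Acylation next to a bulky silyloxy group is crowded. A7 would need prenylated precursors for both rings and an asymmetric C–O bond formation.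
- Comparison: the chosen plan keeps the stereocentre out of harm under neutral conditions and is far shorter.

Key step: step 4

Remark on the chemistry: flavanone numbering is used (O1, C2–C4, C4a, C5–C8, C8a; ring B C1'–C6'), and commercial (S)-hesperetin is assumed to be enantiomerically pure, to be confirmed by chiral HPLC before use.

## Route

Step 1
Reactants: 1 (S)-hesperetin; 2 triisopropylsilyl chloride
Product: 3 (S)-7-O-(triisopropylsilyl)hesperetin
Conditions: 2 (1.05 equiv), i-Pr2NEt (1.2 equiv), DMF, −20 → 0 °C
Reagents that add atoms: triisopropylsilyl chloride (2), CC(C)[Si](Cl)(C(C)C)C(C)C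
Why: Phenol silylation; the 7-OH is a vinylogous carboxylic acid (para to C4=O) and is the only phenol ionised by the tertiary amine, while the 5-OH is locked in a hydrogen bond and the 3'-OH is less acidic and flanked by the methoxy group. The triisopropylsilyl group is chosen because it should survive the amidine base of step 2.

Step 2
Reactants: 3 (S)-7-O-(triisopropylsilyl)hesperetin; 4 2-methylbut-3-yn-2-ol; 5 trifluoroacetic anhydride
Product: 7 (S)-5,3'-bis-O-(2-methylbut-3-yn-2-yl)-7-O-(triisopropylsilyl)hesperetin, via 2-methylbut-3-yn-2-yl trifluoroacetate 6 (not isolated)
Conditions: 4 (3.4 equiv), 5 (3.4 equiv), DBU (3.8 equiv), MeCN, −5 °C, 30 min; then added to 3, DBU (2.4 equiv), CuCl2·2H2O (1 mol %), MeCN, −5 → 0 °C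
Reagents that add atoms: 2-methylbut-3-yn-2-ol (4), CC(C)(O)C#C, delivered as its trifluoroacetate (6), CC(C)(OC(=O)C(F)(F)F)C#C
Why: Copper-catalysed propargylic etherification of phenols: the copper acetylide of 6 ionises to an electrophilic copper allenylidene that is captured at its tertiary carbon by the DBU phenoxides of O3' and of the chelated O5, an SN1-like capture suited to hindered and electron-poor phenols. The low temperature and short exposure limit retro-oxa-Michael opening at C2.

Step 3
Reactants: 7 (S)-5,3'-bis-O-(2-methylbut-3-yn-2-yl)-7-O-(triisopropylsilyl)hesperetin
Product: 8 (S)-5,3'-bis-O-(2-methylbut-3-en-2-yl)-7-O-(triisopropylsilyl)hesperetin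
Conditions: H2 (1 atm), Pd/CaCO3 poisoned with Pb(OAc)2 (5 wt % Pd), quinoline, EtOAc, 0 °C, stopped after 2 equiv H2
Reagents that add atoms: none
Why: Semihydrogenation of terminal alkynes on poisoned palladium; the alkynes bind far more strongly than the monosubstituted alkenes they give, and metering the hydrogen uptake should stop the reaction at the diene, while the aryl ketone, the silyl ether and the benzylic C2–O1 bond are inert under these conditions. Any early [3,3] shift of 8 would only anticipate step 4.

Step 4
Reactants: 8 (S)-5,3'-bis-O-(2-methylbut-3-en-2-yl)-7-O-(triisopropylsilyl)hesperetin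
Product: 9 (S)-6,2'-bis(3-methylbut-2-enyl)-7-O-(triisopropylsilyl)hesperetin
Conditions: Eu(fod)3 (10 mol %), degassed PhMe, 80 → 110 °C, sealed tube
Reagents that add atoms: none
Why: Each aryl 1,1-dimethylallyl ether undergoes a concerted suprafacial [3,3]-sigmatropic (aromatic Claisen) shift through a chair-like six-membered transition state in which the terminal CH2 bonds to the ortho carbon as the O–CMe2 bond breaks, so the allyl unit arrives inverted as a 3-methylbut-2-enyl group on C6 (from O5) and on C2' (from O3'). The two ortho-cyclohexadienones formed carry a hydrogen on the newly substituted carbon and re-aromatise by tautomerisation to the 5- and 3'-phenols, which makes both shifts irreversible. The closest known reaction type is the thermal or Eu(fod)3-catalysed ortho-Claisen rearrangement of aryl 1,1-dimethylallyl ethers to ortho-prenylphenols; trivalent europium should bind the O5/C4=O pair and lower the barrier for the ring A ether, and the ring B ether should follow on warming. No ring is closed and no stereocentre is created; C2 is a spectator, because the medium is free of base and ring C therefore does not open to the chalcone. The selectivity needed is ortho over para and C6 over C8, C2' over C6'. It is secured by the substrate: the second ortho position of O5 is the quaternary C4a and that of O3' is the methoxy-bearing C4', and the fast enolisation of the dienones forestalls a following Cope shift to C8 or C6'. O7 carries a silyl group and no allyl group, so nothing can be delivered to C8 from that side. The relief of crowding at the tertiary ether carbon lets both shifts run well below the temperatures at which ortho-prenylphenols cyclise.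

Step 5
Reactants: 9 (S)-6,2'-bis(3-methylbut-2-enyl)-7-O-(triisopropylsilyl)hesperetin
Product: 10 (S)-6,2'-bis(3-methylbut-2-enyl)hesperetin (CNP0306216.1)
Conditions: TBAF (1.1 equiv), AcOH (1.3 equiv), THF, 0 °C
Reagents that add atoms: none
Why: Fluoride-induced cleavage of an aryl silyl ether, driven by Si–F bond formation and helped by the 7-phenoxide (para to C4=O) being a good leaving group. The acetic acid buffer protonates the phenoxide at once, so ring C should not open and C2 should keep its configuration; the prenyl groups and the other phenols do not react with fluoride.

## Compound list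

1 | (S)-hesperetin, (2S)-5,7-dihydroxy-2-(3-hydroxy-4-methoxyphenyl)chroman-4-one | COc1ccc([C@@H]2CC(=O)c3c(O)cc(O)cc3O2)cc1O | starting material
2 | triisopropylsilyl chloride | CC(C)[Si](Cl)(C(C)C)C(C)C | starting material
3 | (S)-7-O-(triisopropylsilyl)hesperetin, (2S)-5-hydroxy-2-(3-hydroxy-4-methoxyphenyl)-7-(triisopropylsilyloxy)chroman-4-one | COc1ccc([C@@H]2CC(=O)c3c(cc(O[Si](C(C)C)(C(C)C)C(C)C)cc3O)O2)cc1O | intermediate
4 | 2-methylbut-3-yn-2-ol | CC(C)(O)C#C | starting material
5 | trifluoroacetic anhydride | O=C(OC(=O)C(F)(F)F)C(F)(F)F | starting material
6 | 2-methylbut-3-yn-2-yl trifluoroacetate | CC(C)(OC(=O)C(F)(F)F)C#C | intermediate (not isolated)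
7 | (S)-5,3'-bis-O-(2-methylbut-3-yn-2-yl)-7-O-(triisopropylsilyl)hesperetin, (2S)-2-[4-methoxy-3-(2-methylbut-3-yn-2-yloxy)phenyl]-5-(2-methylbut-3-yn-2-yloxy)-7-(triisopropylsilyloxy)chroman-4-one | COc1ccc([C@@H]2CC(=O)c3c(cc(O[Si](C(C)C)(C(C)C)C(C)C)cc3OC(C)(C)C#C)O2)cc1OC(C)(C)C#C | intermediate
8 | (S)-5,3'-bis-O-(2-methylbut-3-en-2-yl)-7-O-(triisopropylsilyl)hesperetin, (2S)-2-[4-methoxy-3-(2-methylbut-3-en-2-yloxy)phenyl]-5-(2-methylbut-3-en-2-yloxy)-7-(triisopropylsilyloxy)chroman-4-one | COc1ccc([C@@H]2CC(=O)c3c(cc(O[Si](C(C)C)(C(C)C)C(C)C)cc3OC(C)(C)C=C)O2)cc1OC(C)(C)C=C | intermediate
9 | (S)-6,2'-bis(3-methylbut-2-enyl)-7-O-(triisopropylsilyl)hesperetin, (2S)-5-hydroxy-2-[3-hydroxy-4-methoxy-2-(3-methylbut-2-enyl)phenyl]-6-(3-methylbut-2-enyl)-7-(triisopropylsilyloxy)chroman-4-one | COc1ccc([C@@H]2CC(=O)c3c(cc(O[Si](C(C)C)(C(C)C)C(C)C)c(CC=C(C)C)c3O)O2)c(CC=C(C)C)c1O | intermediate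
10 | (S)-6,2'-bis(3-methylbut-2-enyl)hesperetin, (2S)-5,7-dihydroxy-2-[3-hydroxy-4-methoxy-2-(3-methylbut-2-enyl)phenyl]-6-(3-methylbut-2-enyl)chroman-4-one (CNP0306216.1) | COc1ccc([C@@H]2CC(=O)c3c(cc(O)c(CC=C(C)C)c3O)O2)c(CC=C(C)C)c1O | target

## Step count and least certain steps

Total step count: 5. Longest linear sequence: 5 (1 → 3 → 7 → 8 → 9 → 10; 6 is made and consumed in the flask of step 2).

**Step 2 (etherification).** Most likely to go wrong: incomplete alkylation of the hydrogen-bonded, peri-hindered O5 by a tertiary electrophile. The amidine base may also cause retro-oxa-Michael opening of ring C (erosion of configuration at C2) or transfer of the silyl group from O7. Fallback, setting out from 3 and returning at 8: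
- 2-Methylbut-3-en-2-ol is converted with n-BuLi and Boc2O into tert-butyl 2-methylbut-3-en-2-yl carbonate F1.
- 3 is treated with F1 and Pd(PPh3)4 (zerovalent palladium) in THF at 0 °C. Decarboxylative ionisation gives a 1,1-dimethylallyl palladium cation and tert-butoxide, which deprotonates the phenols; the phenoxides attack the more substituted allyl terminus under kinetic control (Tsuji–Trost O-allylation).
- No amine base is present, and 7 and the hydrogenation of step 3 are bypassed.
- Should O5 refuse tertiary electrophiles altogether, the fallback for step 4 also starts from 3 and needs only a primary ether at O5.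

**Step 4 (key step).** Most likely to go wrong: heterolysis of the tertiary allyl ethers competing with the concerted shift (loss of isoprene, or ion-pair recombination at C8 or C6'). The two shifts may also run at unequal rates, so that the first-formed ortho-prenylphenol stays under Lewis-acidic heat and adds its hydroxyl across the prenyl double bond. Fallback, setting out from 3 and returning at 9, forming the same two C–C bonds from primary ethers that cannot ionise:
- Mitsunobu etherification of both free phenols of 3 with allyl alcohol (PPh3, DIAD, THF, 0 °C → rt; neutral, and a reaction type that alkylates ortho-acyl phenols) gives (S)-5,3'-bis-O-allyl-7-O-(triisopropylsilyl)hesperetin F2.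
- Double aromatic Claisen rearrangement (Eu(fod)3 in PhMe, or PhNEt2 at about 180 °C) gives (S)-6,2'-diallyl-7-O-(triisopropylsilyl)hesperetin F3. The regiochemical argument is the same as in step 4.
- Olefin cross-metathesis with excess 2-methyl-2-butene (second-generation Grubbs catalyst, CH2Cl2, 40 °C) turns each allyl group into a prenyl group and gives 9.
- The price is a hotter rearrangement and one more step; the enantiomeric purity would have to be checked after the heating.

**Step 3 (semihydrogenation).** Most likely to go wrong: over-reduction of the newly formed vinyl groups to ethyl groups, because the monosubstituted alkenes remain on the catalyst once the alkyne is consumed; the saturated ethers would be hard to separate and cannot rearrange. Fallback, setting out from 7 and returning at 8: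
- Both terminal alkynes are monohydroborated with dicyclohexylborane (THF, 0 °C) to the bis(alkenylborane) (S)-5,3'-bis-O-[(E)-4-(dicyclohexylboryl)-2-methylbut-3-en-2-yl]-7-O-(triisopropylsilyl)hesperetin F4, which is not isolated.
- Protonolysis of the two C–B bonds with acetic acid at room temperature gives 8.
- A stoichiometric hydrometalation followed by protonolysis cannot go past the alkene stage. The electron-rich, hindered C4 ketone is expected to react more slowly with the bulky borane than the alkynes do; this is the limit of the fallback.

**Step 5 (desilylation).** Most likely to go wrong: slow cleavage at O7, now flanked by the C6 prenyl group, tempting the use of more or unbuffered fluoride, which would lead to phenoxide-driven opening of ring C and loss of configuration at C2 on the most advanced material. Fallback, setting out from 8 and returning at 10, with the last two operations in reverse order: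
- 8 is desilylated with TBAF/AcOH while O7 is still unhindered, giving (S)-5,3'-bis-O-(2-methylbut-3-en-2-yl)hesperetin F5.
- The double Claisen rearrangement of F5 under the conditions of step 4 gives 10 directly. The free 7-OH carries no allyl group and cannot interfere, and no deprotection follows the rearrangement.

## Further compounds

F1 | step 2 | tert-butyl 2-methylbut-3-en-2-yl carbonate | CC(C)(C)OC(=O)OC(C)(C)C=C
F2 | step 4 | (S)-5,3'-bis-O-allyl-7-O-(triisopropylsilyl)hesperetin | COc1ccc([C@@H]2CC(=O)c3c(cc(O[Si](C(C)C)(C(C)C)C(C)C)cc3OCC=C)O2)cc1OCC=C
F3 | step 4 | (S)-6,2'-diallyl-7-O-(triisopropylsilyl)hesperetin | COc1ccc([C@@H]2CC(=O)c3c(cc(O[Si](C(C)C)(C(C)C)C(C)C)c(CC=C)c3O)O2)c(CC=C)c1O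
F4 | step 3 | (S)-5,3'-bis-O-[(E)-4-(dicyclohexylboryl)-2-methylbut-3-en-2-yl]-7-O-(triisopropylsilyl)hesperetin | COc1ccc([C@@H]2CC(=O)c3c(cc(O[Si](C(C)C)(C(C)C)C(C)C)cc3OC(C)(C)/C=C/B(C4CCCCC4)C4CCCCC4)O2)cc1OC(C)(C)/C=C/B(C5CCCCC5)C5CCCCC5
F5 | step 5 | (S)-5,3'-bis-O-(2-methylbut-3-en-2-yl)hesperetin | COc1ccc([C@@H]2CC(=O)c3c(cc(O)cc3OC(C)(C)C=C)O2)cc1OC(C)(C)C=C
A1 | alternative 1 | 2-iodo-3,5-bis(methoxymethoxy)-4-(3-methylbut-2-enyl)phenol | Oc1cc(OCOC)c(CC=C(C)C)c(OCOC)c1I
A2 | alternative 1 | 1-ethynyl-4-methoxy-3-(methoxymethoxy)-2-(3-methylbut-2-enyl)benzene | COCOc1c(OC)ccc(C#C)c1CC=C(C)C
A3 | alternative 1 | 5,7,3'-tris-O-(methoxymethyl)-6,2'-bis(3-methylbut-2-enyl)-4'-methoxyflavone | COc1ccc(-c2cc(=O)c3c(cc(OCOC)c(CC=C(C)C)c3OCOC)o2)c(CC=C(C)C)c1OCOC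
A4 | alternative 2 | 3-methoxyfuran | COc1ccoc1
A5 | alternative 2 | methyl 6-methylhept-5-en-2-ynoate | COC(=O)C#CCC=C(C)C
A6 | alternative 2 | methyl 3-hydroxy-4-methoxy-2-(3-methylbut-2-enyl)benzoate | COC(=O)c1ccc(OC)c(O)c1CC=C(C)C
A7 | alternative 3 | (S)-3-[3,5-bis(tert-butyldimethylsilyloxy)-4-(3-methylbut-2-enyl)phenoxy]-3-[3-(tert-butyldimethylsilyloxy)-4-methoxy-2-(3-methylbut-2-enyl)phenyl]propanoyl chloride | COc1ccc([C@H](CC(=O)Cl)Oc2cc(O[Si](C)(C)C(C)(C)C)c(CC=C(C)C)c(O[Si](C)(C)C(C)(C)C)c2)c(CC=C(C)C)c1O[Si](C)(C)C(C)(C)C
A8 | alternative 3 | (S)-5,7,3'-tris-O-(tert-butyldimethylsilyl)-6,2'-bis(3-methylbut-2-enyl)hesperetin | COc1ccc([C@@H]2CC(=O)c3c(cc(O[Si](C)(C)C(C)(C)C)c(CC=C(C)C)c3O[Si](C)(C)C(C)(C)C)O2)c(CC=C(C)C)c1O[Si](C)(C)C(C)(C)C
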